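The numbers in the tables come from a simulation with constants of no real substance, and the scatter is random.

common to all: J 0.41 M (fed, over 12 min)
- eta: Z 0.34 M; run made earlier
- delta: Z 0.49 M; run made earlier
- zeta: Z 0.61 M; run made earlier
- noon: Z 0.492 M; time 12 min
- midnight: Z 0.820 M; time 12 min
- winter: Z 0.328 M; time 12 min

| run | time / min | D / % | Q / % | J / % |
|---|---|---|---|---|
| eta | 2.00 | 1.4 | 5.3 | 8.4 |
| eta | 4.00 | 6.1 | 11.8 | 11.8 |
| eta | 6.00 | 9.9 | 15.8 | 16.3 |
| eta | 8.00 | 12.2 | 17.9 | 23.1 |
| delta | 1.00 | 0.8 | 2.5 | 6.1 |
| delta | 3.00 | 5.3 | 9.2 | 8.5 |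
| delta | 5.00 | 10.3 | 12.8 | 9.3 |
| delta | 8.00 | 14.9 | 17.6 | 15.7 |
| zeta | 0.667 | 0.4 | 2.1 | 3.4 |
| zeta | 1.50 | 2.5 | 4.5 | 5.3 |
| zeta | 4.00 | 8.4 | 10.1 | 7.7 |
| zeta | 8.00 | 15.6 | 15.3 | 12.0 |

(standard deviation of a reading: 0.5 percentage points)

- which of these holds the largest part of the J at the end of noon (D / J / L / Q)
- which of these holds the largest part of the J at the end of midnight (D / J / L / Q)
- which of these holds the largest part of the J at the end of winter (D / J / L / Q)
- final D in midnight, as a percentage of the J charged

- the numbers in the tables scatter by 0.5 percentage points (one standard deviation)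
- percentages count the whole charge, also what has not yet gone in

- An easy step first: Q holds one Z, D two and L 3, so we keep books on Z, the limiting reagent, in fractions of the J charge.
- The budget of Z is 2.00 in midnight, 1.20 in noon and 0.800 in winter, each short of the 3 that full L takes.
- We read the entries from zeta at 8.00 min, when 66.7% of the J has gone in.
- In zeta, J, Q and D stand at 12.0%, 15.3% and 15.6%, and we book the missing 23.8% as L.
- These entries put zeta's Z spent at 1.18 of the J charge.
- Our turnover count, the Z spent per J fed, is therefore 1.77 as a reading.
- Midnight has more budget than this count asks, so we expect 0.233 of Z left at the end. The booked L in zeta already exceeds J, Q and D, so we name L for midnight.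
- Noon has less budget than the count asks, so at this count its budget covers 67.9% of the feed. We expect J near 32.1% and name J.
- Winter has less budget than noon, and at this count it covers 45.3% of the feed. We expect J near 54.7% and name J, though the count comes from a richer flask.
- The forecast gives J for noon, L for midnight, J for winter and 20.5% of D in midnight, reasoning that “the steps are of similar speed”.
- The flasks give J in noon, L in midnight, J in winter and 18.2% of D in midnight.

    J + Z → Q (k = 0.0390 /M/s)
    Z + D → L (k = 0.0150 /M/s)
    J + Q → G (k = 0.0110 /M/s)
    Z + Q → D (k = 0.0220 /M/s)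

Midnight ends its feed with 12% of its Z left, so its count stands at 1.76. This flask is not at rest. By 120 min its Z is at 0% and its count has reached 2.00. Its J falls from 18.2% to 0.247%, L rises to 46.0%, and G, whose percentage counts both J that each G holds, rises to 23.7%. Winter ends its feed at a count of 0.774, with J at 41.3% against our 54.7%. By 120 min its Z is at 0% and its J is at 20.3%. D in midnight goes from 18.2% to 20.1%.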